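Readings and results were computed for an exercise, noise included.

The autumn run is the noon run with 25.0 mM of product added at the start. By 17 min it has made 22.6 mM against 22.77 mM in the noon run, a gap smaller than twice the scatter, so at that reading you can see no effect of added product.

| flask | starting material | free catalyst | product | time |
|---|---|---|---|---|
| noon | 50.0 mM | 2.50 mM |  |  |
| spring | 20.0 mM | 2.50 mM |  |  |
| dawn | 25.0 mM | 2.50 mM |  |  |
| autumn | 50.0 mM | 2.50 mM | 25.0 mM |  |
| midnight | 50.0 mM | 2.50 mM |  | 100 min |

| run | time / min | [product] / mM |
|---|---|---|
| noon run | 0.61 | 6.16 |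
| noon run | 1.8 | 12.59 |
| noon run | 3.5 | 16.58 |
| noon run | 5.6 | 19.07 |
| noon run | 8.0 | 20.44 |
| noon run | 11 | 21.33 |
| noon run | 14 | 22.39 |
| noon run | 17 | 22.77 |
| spring run | 0.61 | 2.41 |
| spring run | 1.8 | 5.68 |
| spring run | 3.5 | 7.32 |
| spring run | 5.6 | 9.20 |
| spring run | 8.0 | 10.22 |
| spring run | 11 | 11.21 |
| spring run | 14 | 11.67 |
| spring run | 17 | 12.05 |
| dawn run | 0.61 | 3.04 |
| dawn run | 1.8 | 6.48 |
| dawn run | 3.5 | 9.41 |
| dawn run | 5.6 | 11.03 |
| dawn run | 8.0 | 12.33 |
| dawn run | 11 | 12.94 |
| dawn run | 14 | 13.59 |
| dawn run | 17 | 13.67 |
| autumn run | 0.61 | 30.44 |
| autumn run | 1.8 | 37.30 |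
| autumn run | 3.5 | 41.46 |
| autumn run | 5.6 | 44.16 |
| autumn run | 8.0 | 45.59 |
| autumn run | 11 | 46.82 |
| autumn run | 14 | 47.76 |
| autumn run | 17 | 47.60 |

(scatter of a reading: 0.2 mM)

- how the opening rate goes with [starting material] round the charge of the noon run: the exponent of the rate at two percent of starting material gone to product (one fixed amount of product, the same in the runs compared)
- product in the midnight run at 100 min, as a share of the starting material charged

- Overall: starting material -> product, with free catalyst as catalyst.
- Constant volume, constant temperature.
- An order is taken over about fifteen percent of the charge, up and down.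

The midnight run has the charge of the noon run, so you may treat it as the noon run left standing until 100 min.

Take the opening first. The first noon reading over the first spring reading is 2.56, for a charge ratio of 2.50. That reads as an exponent of 1.02, so I reckon the opening as pseudo-first-order in starting material.

The far end needs something else: how quickly the noon curve stops. Its rate is 0.571 mM min⁻¹ between 5.6 min and 8.0 min, but 0.259 mM min⁻¹ between 8.0 min and 17 min. The centres of these spans lie 5.70 min apart. So I take the fade time, the time in which the noon rate falls by a factor e, as 7.21 min.

Carried to the last reading, the rate is 0.139 mM min⁻¹. A rate fading this way adds that rate times the fade time, 1.00 mM. On this fading law, hardly any of that rate is left at 100 min, so my reckoning ends at 47.5% of the charge.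

The forecast gives an order of 1 and a midnight product of 48% of the charge, the latter a little above mine, and says: “The catalyst must be dying.”

The flask gives an order of 1.1 round the noon charge, and the midnight run holds 49.4% of its charge as product at 100 min.

    free catalyst + starting material → product + free catalyst (102.6 L mol⁻¹ min⁻¹)
    2 free catalyst → 2 spent catalyst (71.40 L mol⁻¹ min⁻¹)
    2 starting material → homo dimer (3.456 L mol⁻¹ min⁻¹)

At the noon charge, starting material opens by going to homo dimer at 17.3 mM min⁻¹, against 12.8 mM min⁻¹ to product. The midnight product stands 1.92 mM above the last noon reading, about twice my tail. In the autumn run, the fade time applied to the earlier noon rate gives 2.48 mM between 8.0 min and 17 min, and the readings there rise by 2.01 mM.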